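**Plan**

- Last disconnections: the three methyl esters (acyl–OMe) and the two ring-A aryl methyl ethers (ArO–Me).
- Pyrone (ring C): C2'–C6' plus the carboxyl carbon on C6' are the six carbons of a 3,4-dihydroxyphenyl ring bonded to C1 through the carbon that becomes C4'. Opening O1'–C2' and taking out the O2-derived oxygen restores the C4''–C5'' bond of a pendant catechol.
- Ring B is cut at C3=C4 (aldol condensation), C2–C3 (enolate alkylation), C1–C1'' (conjugate arylation) and C1–C8a (Heck reaction).
- Forward: ring A is bought; the chain is joined by Heck reaction, arylation and alkylation; ring B closes in step 8; ring C arises in step 10, when O2 cleaves the pendant benzene ring and it closes again through oxygen.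
- Stereochemistry: C1 (R) comes from the chiral rhodium catalyst in step 5; C2 (S) is set in step 8 by equilibration to the trans diester, relayed from C1.

Key step: step 10

Locants: core C1–C8a as in 1,2-dihydronaphthalene; pyrone O1', C2'–C6'; pendant benzene ring C1''–C6'', with C1'' on C1 and hydroxyls on C3'' and C4''.
Remark: C2 is carried as an epimer mixture from step 6 to step 8. The iron–triazacyclononane complex of step 10 is counted as a mediator that the oxygenation returns unchanged, although one equivalent is charged.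

**Step 1**
Reactants: 1 (2-bromo-4,5-dimethoxybenzaldehyde)
Product: 2 acetal 2-(2-bromo-4,5-dimethoxyphenyl)-1,3-dioxolane
Conditions: ethylene glycol, TsOH·H2O (cat.), toluene, reflux, Dean–Stark
Reagents that add atoms: ethylene glycol, OCCO
Why: Acid-catalysed acetalisation with azeotropic water removal masks the aldehyde, which would otherwise undergo rhodium-mediated 1,2-arylation and aldol reactions in steps 5 and 6.

**Step 2**
Reactants: 2 (acetal bromide); 3 (methyl acrylate)
Product: 4 cinnamate methyl (2E)-3-[2-(1,3-dioxolan-2-yl)-4,5-dimethoxyphenyl]prop-2-enoate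
Conditions: Pd(OAc)2 (5 mol %), P(o-tol)3, Et3N, DMF, 110 °C
Reagents that add atoms: none
Why: Mizoroki–Heck reaction (oxidative addition to zerovalent palladium, syn insertion, syn β-hydride elimination) gives the E-enoate and forms the C1–C8a bond; the dioxolane is inert to the amine base.

**Step 3**
Reactants: 5 (4-bromocatechol)
Product: 6 ketal 5-bromo-2,2-dimethyl-1,3-benzodioxole
Conditions: 2,2-dimethoxypropane, TsOH·H2O (cat.), toluene, reflux, 4 Å MS (Soxhlet)
Reagents that add atoms: 2,2-dimethoxypropane, COC(C)(C)OC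
Why: Acid-catalysed transketalisation with removal of methanol gives the isopropylidene ketal, a catechol mask that withstands organolithium, enolate and alkoxide steps and is later removed by aqueous TFA without touching aryl methyl ethers.

**Step 4**
Reactants: 6 (bromo ketal)
Product: 7 boronic acid (2,2-dimethyl-1,3-benzodioxol-5-yl)boronic acid
Conditions: n-BuLi, THF, −78 °C; B(OiPr)3, −78 → 20 °C; dil. HCl to pH 5, 0 °C
Reagents that add atoms: triisopropyl borate, CC(C)OB(OC(C)C)OC(C)C; water, O
Why: Bromine–lithium exchange, borate trapping and mild hydrolysis is the standard route to arylboronic acids, and the ketal tolerates the brief cold quench.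

**Step 5**
Reactants: 4 (cinnamate); 7 (boronic acid, 3 equiv)
Product: 8 methyl (3R)-3-(2,2-dimethyl-1,3-benzodioxol-5-yl)-3-[2-(1,3-dioxolan-2-yl)-4,5-dimethoxyphenyl]propanoate
Conditions: [Rh(OH)((S)-binap)]2 (3 mol % Rh), 1,4-dioxane/H2O 10:1, 50 °C
Reagents that add atoms: none
Why: Hayashi–Miyaura asymmetric conjugate arylation, in which the (S)-BINAP aryl–rhodium species should insert the E-enoate on the si face of its α-carbon and so set the future C1 as R; the hydroxo complex needs no added base, so the methyl ester is not saponified.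

**Step 6**
Reactants: 8 (diarylpropanoate); 9 (methyl bromoacetate)
Product: 10 dimethyl 2-[(R)-(2,2-dimethyl-1,3-benzodioxol-5-yl)[2-(1,3-dioxolan-2-yl)-4,5-dimethoxyphenyl]methyl]butanedioate (both epimers at C2)
Conditions: LDA, THF, −78 °C; 9, DMPU, −78 → −30 °C
Reagents that add atoms: none
Why: Alkylation of the lithium ester enolate with the reactive α-bromo ester forms the C2–C3 bond, the diarylmethine C–H being far less acidic; both C2 epimers are usable because step 8 equilibrates this centre.

**Step 7**
Reactants: 10 (succinate acetal)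
Product: 11 dimethyl 2-[(R)-(2,2-dimethyl-1,3-benzodioxol-5-yl)(2-formyl-4,5-dimethoxyphenyl)methyl]butanedioate (both epimers at C2)
Conditions: 0.5 M HCl, THF/H2O, 20 °C
Reagents that add atoms: water, O
Why: Acetal hydrolysis, selective because the dioxolane of a p-methoxybenzaldehyde ionises far faster than the catechol ketal.

**Step 8**
Reactants: 11 (aldehyde diester)
Product: 12 dimethyl (1R,2S)-1-(2,2-dimethyl-1,3-benzodioxol-5-yl)-6,7-dimethoxy-1,2-dihydronaphthalene-2,3-dicarboxylate
Conditions: NaOMe (0.5 equiv), MeOH, 3 Å MS, 0 → 40 °C; AcOH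
Reagents that add atoms: none
Why: Intramolecular aldol condensation (6-exo-trig addition of the CH2 ester enolate to the aldehyde, then E1cB loss of water) closes ring B irreversibly as the aryl-conjugated enoate, while methoxide equilibrates the ester-bearing C2 to the more stable trans arrangement (2S) relative to the fixed C1; the five-membered aldol through C2 is reversible and cannot dehydrate.

**Step 9**
Reactants: 12 (ketal diester)
Product: 13 dimethyl (1R,2S)-1-(3,4-dihydroxyphenyl)-6,7-dimethoxy-1,2-dihydronaphthalene-2,3-dicarboxylate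
Conditions: TFA/H2O 9:1, 0 → 20 °C, argon
Reagents that add atoms: none
Why: Acid hydrolysis of the isopropylidene ketal frees only the pendant catechol; aryl methyl ethers, methyl esters and the enoate are stable, and no base touches C1 or C2.

**Step 10**
Reactants: 13 (pendant catechol)
Product: 17 dimethyl (1R,2S)-6,7-dimethoxy-1-[6-(methoxycarbonyl)-2-oxo-2H-pyran-4-yl]-1,2-dihydronaphthalene-2,3-dicarboxylate, via keto lactone 14 (not isolated), via semialdehyde ester 15 (not isolated), via lactol 16 (not isolated)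
Conditions: FeCl2·4H2O (1 equiv), 1,4,7-triazacyclononane (1 equiv), pyridine (3 equiv), O2 (1 atm), MeOH, 20 °C; 0.5 M HCl wash, extraction into CH2Cl2; activated MnO2 (10 equiv), CH2Cl2, 20 °C
Reagents that add atoms: dioxygen, O=O; methanol, CO
Why: Proposed new method: the pendant catechol chelates the triazacyclononane-capped divalent iron, O2 takes the free cis site and bonds to C4'' to give an iron alkylperoxide, and a Criegee-type shift of the alkenyl carbon C5'' from C4'' to oxygen gives the ring-expanded keto lactone 14, which methanol opens at the C4'' acyl carbon to the 2-hydroxymuconate semialdehyde ester 15. The enol oxygen on old C3'' then adds to the aldehyde carbon (old C5'') in a 6-exo-trig hemiacetalisation (equally an oxa-6π closure of the cis-dienone tautomer), which makes the O1'–C2' bond and ring C as lactol 16, and MnO2 dehydrogenates this allylic lactol to the aromatic pyrone 17. The closest known reaction types are the FeCl2/triazacyclononane/pyridine/O2 cleavage of simple catechols to 2-hydroxymuconate semialdehyde methyl esters and the enzymatic distal cleavage, hemiacetal closure and dehydrogenation that turn protocatechuate or L-DOPA into 4-substituted 2-pyrone-6-carboxylic acids; the sequence has not been shown on a catechol of this size, nor carried through to the pyrone by chemical means. No stereocentre is made (the lactol carbon of 16 becomes the carbonyl), and C1 and C2 should be safe because the medium is near neutral and C1 becomes vinylogously acidic only once 17 exists. Three selectivities are needed: ring A cannot react because its methyl ethers cannot chelate iron; alkenyl (extradiol) rather than acyl (intradiol) migration is favoured by the facial tridentate amine, which leaves O2 cis to the catecholate; and the distal C4''–C5'' bond should be preferred over the proximal C2''–C3'' bond, because the hydroxyl on C3'' (meta to the alkyl substituent) is the more acidic one, making C4'' the enolate-type carbon that meets O2, and because the bulky C1 substituent crowds the proximal flank.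

**Step 11**
Reactants: 17 (pyrone triester)
Product: 18 dimethyl (1R,2S)-6,7-dihydroxy-1-[6-(methoxycarbonyl)-2-oxo-2H-pyran-4-yl]-1,2-dihydronaphthalene-2,3-dicarboxylate
Conditions: BBr3 (6 equiv), CH2Cl2, −78 → 0 °C; ice-water
Reagents that add atoms: none
Why: Lewis-acid ether cleavage, in which BBr3 binds the aryl methyl ethers and bromide removes the methyl groups by SN2 at low temperature; the pyrone, the enoate and both stereocentres should persist because no base is present.

**Step 12**
Reactants: 18 (ring-A catechol triester)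
Product: 19 (1R,2S)-1-(6-carboxy-2-oxo-2H-pyran-4-yl)-6,7-dihydroxy-1,2-dihydronaphthalene-2,3-dicarboxylic acid
Conditions: 3 M HCl/1,4-dioxane 1:1, 70 °C, argon
Reagents that add atoms: water, O
Why: Acid-catalysed ester hydrolysis (AAC2) frees the three acids without base, which would open the pyrone or deprotonate the now acidic C1–H; the pyrone acid is the closed, acid-stable form of its hydroxymuconic acid, and trans is the stable arrangement at C2.

**Compound list**

1 | 2-bromo-4,5-dimethoxybenzaldehyde | COc1cc(Br)c(C=O)cc1OC | starting material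
2 | 2-(2-bromo-4,5-dimethoxyphenyl)-1,3-dioxolane | COc1cc(Br)c(C2OCCO2)cc1OC | intermediate
3 | methyl acrylate | C=CC(=O)OC | starting material
4 | methyl (2E)-3-[2-(1,3-dioxolan-2-yl)-4,5-dimethoxyphenyl]prop-2-enoate | COC(=O)/C=C/c1cc(OC)c(OC)cc1C1OCCO1 | intermediate
5 | 4-bromocatechol | Oc1ccc(Br)cc1O | starting material
6 | 5-bromo-2,2-dimethyl-1,3-benzodioxole | CC1(C)Oc2ccc(Br)cc2O1 | intermediate
7 | (2,2-dimethyl-1,3-benzodioxol-5-yl)boronic acid | CC1(C)Oc2ccc(B(O)O)cc2O1 | intermediate
8 | methyl (3R)-3-(2,2-dimethyl-1,3-benzodioxol-5-yl)-3-[2-(1,3-dioxolan-2-yl)-4,5-dimethoxyphenyl]propanoate | COC(=O)C[C@H](c1ccc2OC(C)(C)Oc2c1)c1cc(OC)c(OC)cc1C1OCCO1 | intermediate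
9 | methyl bromoacetate | COC(=O)CBr | starting material
10 | dimethyl 2-[(R)-(2,2-dimethyl-1,3-benzodioxol-5-yl)[2-(1,3-dioxolan-2-yl)-4,5-dimethoxyphenyl]methyl]butanedioate, both C2 epimers | COC(=O)CC(C(=O)OC)[C@H](c1ccc2OC(C)(C)Oc2c1)c1cc(OC)c(OC)cc1C1OCCO1 | intermediate
11 | dimethyl 2-[(R)-(2,2-dimethyl-1,3-benzodioxol-5-yl)(2-formyl-4,5-dimethoxyphenyl)methyl]butanedioate, both C2 epimers | COC(=O)CC(C(=O)OC)[C@H](c1ccc2OC(C)(C)Oc2c1)c1cc(OC)c(OC)cc1C=O | intermediate
12 | dimethyl (1R,2S)-1-(2,2-dimethyl-1,3-benzodioxol-5-yl)-6,7-dimethoxy-1,2-dihydronaphthalene-2,3-dicarboxylate | COC(=O)C1=Cc2cc(OC)c(OC)cc2[C@@H](c2ccc3OC(C)(C)Oc3c2)[C@@H]1C(=O)OC | intermediate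
13 | dimethyl (1R,2S)-1-(3,4-dihydroxyphenyl)-6,7-dimethoxy-1,2-dihydronaphthalene-2,3-dicarboxylate | COC(=O)C1=Cc2cc(OC)c(OC)cc2[C@@H](c2ccc(O)c(O)c2)[C@@H]1C(=O)OC | intermediate
14 | keto lactone: 13 with the catechol ring replaced by 2,3-dioxo-2,3-dihydrooxepin-5-yl (C1 and C2 as in 13) | COC(=O)C1=Cc2cc(OC)c(OC)cc2[C@@H](C2=CC(=O)C(=O)OC=C2)[C@@H]1C(=O)OC | intermediate
15 | semialdehyde ester: C1 carries C4 of methyl 2-hydroxy-6-oxohexa-2,4-dienoate, aldehyde cis to C3 across C4=C5, enol geometry open (C1 and C2 as in 13) | COC(=O)C1=Cc2cc(OC)c(OC)cc2[C@@H](C(/C=C(O)C(=O)OC)=C/C=O)[C@@H]1C(=O)OC | intermediate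
16 | lactol: C1 carries 2-hydroxy-6-(methoxycarbonyl)-2H-pyran-4-yl, both epimers at the lactol carbon (C1 and C2 as in 13) | COC(=O)C1=Cc2cc(OC)c(OC)cc2[C@@H](C2=CC(O)OC(C(=O)OC)=C2)[C@@H]1C(=O)OC | intermediate
17 | dimethyl (1R,2S)-6,7-dimethoxy-1-[6-(methoxycarbonyl)-2-oxo-2H-pyran-4-yl]-1,2-dihydronaphthalene-2,3-dicarboxylate | COC(=O)C1=Cc2cc(OC)c(OC)cc2[C@@H](c2cc(C(=O)OC)oc(=O)c2)[C@@H]1C(=O)OC | intermediate
18 | dimethyl (1R,2S)-6,7-dihydroxy-1-[6-(methoxycarbonyl)-2-oxo-2H-pyran-4-yl]-1,2-dihydronaphthalene-2,3-dicarboxylate | COC(=O)C1=Cc2cc(O)c(O)cc2[C@@H](c2cc(C(=O)OC)oc(=O)c2)[C@@H]1C(=O)OC | intermediate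
19 | (1R,2S)-1-(6-carboxy-2-oxo-2H-pyran-4-yl)-6,7-dihydroxy-1,2-dihydronaphthalene-2,3-dicarboxylic acid | O=C(O)C1=Cc2cc(O)c(O)cc2[C@@H](c2cc(C(=O)O)oc(=O)c2)[C@@H]1C(=O)O | target

**Count**

Total steps: 12. Longest linear sequence: 10 steps (1 → 2 → 4 → 8 → 10 → 11 → 12 → 13 → 17 → 18 → 19).

**Steps most likely to fail**

1. Step 10. The oxygenation may stall on the hindered catecholate, with iron autoxidising instead. Ring cleavage may run on the proximal flank or by acyl migration. The keto lactone may lose CO before methanol opens it, and the ring-opened ester may be over-oxidised at the MnO2 stage.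
 The fallback uses known chemistry and puts the extra oxidation level into the substrate. A pendant 3,4,5-trihydroxyphenyl ring is symmetric, and peracid cleavage of o-dihydroxyarenes to muconic acids gives the same hydroxymuconate skeleton already at the acid level, so no regiochemical choice and no lactol oxidation remain. It sets out from 4. Conjugate arylation as in step 5 with 3,4,5-tris(benzyloxy)phenylboronic acid should give methyl (3R)-3-[2-(1,3-dioxolan-2-yl)-4,5-dimethoxyphenyl]-3-[3,4,5-tris(benzyloxy)phenyl]propanoate F1. Alkylation with 9 as in step 6 gives the succinate F2, dilute HCl the aldehyde F3, and NaOMe in MeOH the tribenzyloxy dihydronaphthalene diester F4. BCl3 with pentamethylbenzene in CH2Cl2 at −78 °C removes the benzyl groups to give the triol F5. Peracetic acid in AcOH at 20 °C then cleaves the C4''–C5'' bond to the 2-hydroxymuconic acid F6, which lactonises in the acidic medium (oxygen on C3'' onto C5'') to the pyrone acid F7. TMSCHN2 in MeOH/toluene gives 17, where the route is rejoined.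

2. Step 5. Insertion of the ortho-substituted, electron-rich cinnamate may be slow, so that protodeboronation of 7 outruns addition, and facial discrimination may be incomplete.
 The fallback replaces catalyst control by an auxiliary and sets out from 4. LiOH in THF/H2O gives the cinnamic acid F8. PivCl/Et3N converts it to the mixed pivalic anhydride F9, and lithiated (S)-4-phenyl-1,3-oxazolidin-2-one gives the imide F10. The Grignard reagent F11, made from 6 with Mg in THF, is added with CuBr·SMe2 at −40 °C; it should attack anti to the phenyl group of the magnesium-chelated s-cis imide and give the (3R) adduct F12. NaOMe in MeOH at 0 °C releases the auxiliary and returns to the route at 8.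

3. Step 8. Under methoxide, deprotonation of the product at C2 and reprotonation at C4 can move the double bond into the 1,4-dihydro isomer, from which C1 is deprotonated (racemisation) or air-oxidised to the naphthalene. A bridged lactone may also open in Stobbe fashion to the C2 half-ester.
 The fallback separates bond formation from dehydration, so that no alkoxide meets the alkene. It sets out from 11. NaOMe (0.1 equiv) in MeOH at −20 °C stops at the 4-hydroxy-tetrahydronaphthalene diester F13. TsOH·H2O (cat.) in toluene with 4 Å MS at 60 °C eliminates water through the p-methoxybenzylic cation (E1) to give 12 together with its cis epimer F14, and catalytic DBU in toluene equilibrates F14 to 12, where the route is rejoined.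

**Further compounds**

F1 | step 10 | methyl (3R)-3-[2-(1,3-dioxolan-2-yl)-4,5-dimethoxyphenyl]-3-[3,4,5-tris(benzyloxy)phenyl]propanoate | COC(=O)C[C@H](c1cc(OCc2ccccc2)c(OCc2ccccc2)c(OCc2ccccc2)c1)c1cc(OC)c(OC)cc1C1OCCO1
F2 | step 10 | dimethyl 2-{(R)-[2-(1,3-dioxolan-2-yl)-4,5-dimethoxyphenyl][3,4,5-tris(benzyloxy)phenyl]methyl}butanedioate, both C2 epimers | COC(=O)CC(C(=O)OC)[C@H](c1cc(OCc2ccccc2)c(OCc2ccccc2)c(OCc2ccccc2)c1)c1cc(OC)c(OC)cc1C1OCCO1
F3 | step 10 | dimethyl 2-{(R)-(2-formyl-4,5-dimethoxyphenyl)[3,4,5-tris(benzyloxy)phenyl]methyl}butanedioate, both C2 epimers | COC(=O)CC(C(=O)OC)[C@H](c1cc(OCc2ccccc2)c(OCc2ccccc2)c(OCc2ccccc2)c1)c1cc(OC)c(OC)cc1C=O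
F4 | step 10 | dimethyl (1R,2S)-6,7-dimethoxy-1-[3,4,5-tris(benzyloxy)phenyl]-1,2-dihydronaphthalene-2,3-dicarboxylate | COC(=O)C1=Cc2cc(OC)c(OC)cc2[C@@H](c2cc(OCc3ccccc3)c(OCc3ccccc3)c(OCc3ccccc3)c2)[C@@H]1C(=O)OC
F5 | step 10 | dimethyl (1R,2S)-6,7-dimethoxy-1-(3,4,5-trihydroxyphenyl)-1,2-dihydronaphthalene-2,3-dicarboxylate | COC(=O)C1=Cc2cc(OC)c(OC)cc2[C@@H](c2cc(O)c(O)c(O)c2)[C@@H]1C(=O)OC
F6 | step 10 | 2-hydroxymuconic acid: C1 of the core carries C4 of 2-hydroxyhexa-2,4-dienedioic acid, C6 carboxyl cis to C3 (C1 and C2 as in 13) | COC(=O)C1=Cc2cc(OC)c(OC)cc2[C@@H](C(/C=C(O)C(=O)O)=C/C(=O)O)[C@@H]1C(=O)OC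
F7 | step 10 | 4-[(1R,2S)-2,3-bis(methoxycarbonyl)-6,7-dimethoxy-1,2-dihydronaphthalen-1-yl]-2-oxo-2H-pyran-6-carboxylic acid | COC(=O)C1=Cc2cc(OC)c(OC)cc2[C@@H](c2cc(C(=O)O)oc(=O)c2)[C@@H]1C(=O)OC
F8 | step 5 | (2E)-3-[2-(1,3-dioxolan-2-yl)-4,5-dimethoxyphenyl]prop-2-enoic acid | OC(=O)/C=C/c1cc(OC)c(OC)cc1C1OCCO1
F9 | step 5 | mixed anhydride of F8 with pivalic acid | CC(C)(C)C(=O)OC(=O)/C=C/c1cc(OC)c(OC)cc1C1OCCO1
F10 | step 5 | (4S)-3-{(2E)-3-[2-(1,3-dioxolan-2-yl)-4,5-dimethoxyphenyl]prop-2-enoyl}-4-phenyl-1,3-oxazolidin-2-one | O=C(/C=C/c1cc(OC)c(OC)cc1C1OCCO1)N1[C@@H](c2ccccc2)COC1=O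
F11 | step 5 | (2,2-dimethyl-1,3-benzodioxol-5-yl)magnesium bromide | CC1(C)Oc2ccc([Mg]Br)cc2O1
F12 | step 5 | (4S)-3-{(3R)-3-(2,2-dimethyl-1,3-benzodioxol-5-yl)-3-[2-(1,3-dioxolan-2-yl)-4,5-dimethoxyphenyl]propanoyl}-4-phenyl-1,3-oxazolidin-2-one | O=C(C[C@H](c1ccc2OC(C)(C)Oc2c1)c1cc(OC)c(OC)cc1C1OCCO1)N1[C@@H](c2ccccc2)COC1=O
F13 | step 8 | dimethyl (1R)-1-(2,2-dimethyl-1,3-benzodioxol-5-yl)-4-hydroxy-6,7-dimethoxy-1,2,3,4-tetrahydronaphthalene-2,3-dicarboxylate, isomer mixture at C2, C3 and C4 | COC(=O)C1C(O)c2cc(OC)c(OC)cc2[C@@H](c2ccc3OC(C)(C)Oc3c2)C1C(=O)OC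
F14 | step 8 | dimethyl (1R,2R)-1-(2,2-dimethyl-1,3-benzodioxol-5-yl)-6,7-dimethoxy-1,2-dihydronaphthalene-2,3-dicarboxylate (cis epimer of 12) | COC(=O)C1=Cc2cc(OC)c(OC)cc2[C@@H](c2ccc3OC(C)(C)Oc3c2)[C@H]1C(=O)OC
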